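**Strategy.** The route rests on cutting ring A at its two adjacent carbon substituents: the C1–C7 bond (hydroxymethyl carbon) and the C6–C8 bond (benzylic bridge), which sit next to the bromine on C5. Both bonds should form in one operation when 3-bromo-4,5-dimethoxybenzyne (C1≡C6 of ring A) inserts into the carbonyl–methylene bond of a ring B β-ketosulfone. The bromine steers the enolate carbon to C1 and the aroyl group to C6. The aryne precursor is an ortho-silylaryl triflate with silicon on C1 and triflate on C6; the partner is 1-(3-bromo-4,5-dimethoxyphenyl)-2-(phenylsulfonyl)ethanone. Ketone deoxygenation, sulfone-to-aldehyde oxidation, demethylation and a final aldehyde reduction complete the target.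

Key step: step 6

Remark (numbering): ring A of the target is C1 (bears C7, the CH2OH carbon), C2 (H), C3 and C4 (OH), C5 (Br), C6 (bears the bridge carbon C8). Ring B is the 3-bromo-4,5-dihydroxyphenyl ring. Compound names use their own locants.

Remark (precursor design): silicon is placed on the aryne carbon remote from bromine and the triflate next to bromine. The same aryne results, but the fluoride-generated aryl anion can then expel only triflate. The silyl group can also be installed by retro-Brook migration through an aryllithium that is not ortho to bromine, so LiBr loss is excluded.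

Remark (order of the endgame): the phenols are carried as methyl ethers, cleaved at the aldehyde oxidation level. The aldehyde is reduced last, so the para-hydroxybenzylic alcohol of the target never meets BBr3.

Assumption: 2-bromo-3,4-dimethoxybenzaldehyde, 3-bromo-4,5-dimethoxybenzaldehyde and methyl phenyl sulfone are taken as catalogue compounds.

Step 1
Reactants: 1 2-bromo-3,4-dimethoxybenzaldehyde
Product: 3 2-bromo-3,4-dimethoxyphenol, via 2-bromo-3,4-dimethoxyphenyl formate 2 (not isolated)
Conditions: mCPBA, CH2Cl2, 0 °C to rt; then K2CO3 (cat.), MeOH, rt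
Reagents that add atoms: mCPBA, O=C(OO)c1cccc(Cl)c1
Why: Baeyer–Villiger oxidation of an electron-rich benzaldehyde (methoxy para to the formyl carbon) should proceed with aryl migration to the aryl formate, whose mild methanolysis releases the phenol (a Dakin-type overall change).

Step 2
Reactants: 3 2-bromo-3,4-dimethoxyphenol
Product: 4 2-bromo-6-iodo-3,4-dimethoxyphenol
Conditions: N-iodosuccinimide, TsOH·H2O (cat.), MeCN, 0 °C to rt
Reagents that add atoms: N-iodosuccinimide, O=C1CCC(=O)N1I
Why: Electrophilic aromatic iodination should occur at C6, the only free position ortho to the hydroxyl and also para to the C3 methoxy group, since the other free position (C5) is meta to the hydroxyl.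

Step 3
Reactants: 4 2-bromo-6-iodo-3,4-dimethoxyphenol
Product: 7 2-bromo-3,4-dimethoxy-6-(trimethylsilyl)phenyl trifluoromethanesulfonate, via aryl trimethylsilyl ether 5 (not isolated), via lithium 6-silylphenoxide 6 (not isolated)
Conditions: (Me3Si)2NH, THF, 65 °C, then evaporation; n-BuLi (1.05 equiv), THF, −100 to −78 °C; then Tf2O, −78 °C to rt
Reagents that add atoms: hexamethyldisilazane, C[Si](C)(C)N[Si](C)(C)C; trifluoromethanesulfonic anhydride, O=S(=O)(OS(=O)(=O)C(F)(F)F)C(F)(F)F
Why: After O-silylation, iodine–lithium exchange (far faster than bromine–lithium exchange at this temperature) gives an aryllithium ortho to the silyloxy group that undergoes 1,3 retro-Brook migration of silicon from oxygen to carbon, and the phenoxide is triflated in the same flask; the aryllithium is meta to bromine, so LiBr cannot be lost.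

Step 4
Reactants: 8 3-bromo-4,5-dimethoxybenzaldehyde; 9 methyl phenyl sulfone
Product: 11 1-(3-bromo-4,5-dimethoxyphenyl)-2-(phenylsulfonyl)ethan-1-ol (racemic), via (phenylsulfonyl)methyllithium 10 (not isolated)
Conditions: 9, n-BuLi, THF, −78 °C; then 8, −78 °C; 1 M HCl quench
Reagents that add atoms: none
Why: Aldol-type 1,2-addition of the preformed α-sulfonyl carbanion to the aldehyde should give the racemic β-hydroxy sulfone (its stereocentre is removed in step 5), and preforming the anion leaves no free n-BuLi to exchange the aryl bromide.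

Step 5
Reactants: 11 1-(3-bromo-4,5-dimethoxyphenyl)-2-(phenylsulfonyl)ethan-1-ol
Product: 12 1-(3-bromo-4,5-dimethoxyphenyl)-2-(phenylsulfonyl)ethan-1-one
Conditions: Dess–Martin periodinane, CH2Cl2, rt
Reagents that add atoms: none
Why: Dess–Martin oxidation of the secondary benzylic alcohol should give the β-ketosulfone under neutral conditions that leave the aryl bromide and the acidic methylene group untouched.

Step 6
Reactants: 7 2-bromo-3,4-dimethoxy-6-(trimethylsilyl)phenyl trifluoromethanesulfonate; 12 1-(3-bromo-4,5-dimethoxyphenyl)-2-(phenylsulfonyl)ethan-1-one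
Product: 15 [2-bromo-3,4-dimethoxy-6-(phenylsulfonylmethyl)phenyl](3-bromo-4,5-dimethoxyphenyl)methanone, via 3-bromo-4,5-dimethoxybenzyne 13 (not isolated), via cesium benzocyclobutenoxide 14 (not isolated)
Conditions: CsF (3 equiv), MeCN, 60 °C
Reagents that add atoms: none
Why: Fluoride attacks silicon and the aryl anion expels the ortho triflate to give aryne 13 (C1≡C6 of ring A); the enolate of 12 adds through carbon to C1, the aryl anion at C6 closes onto the neighbouring ketone to give 14, and strain-driven retro-aldol cleavage of the C7–C8 bond gives a sulfonyl-stabilised benzylic anion that is protonated to 15. The closest known reaction type is aryne acyl-alkylation, the insertion of arynes from ortho-silylaryl triflates into the carbon–carbon bond of β-ketoesters and β-ketosulfones. The only ring closed is the transient four-membered ring (4-exo-trig attack of the aryl anion on the carbonyl), which opens again, so no lasting ring and no stereocentre result. The step needs regioselectivity in the first addition: the inductively withdrawing bromine on C5 distorts the aryne so that C1 is the more electrophilic terminus and the charge developing at C6 is stabilised next to the C–Br bond, and C1 is also the less hindered end. Intramolecular capture of the C6 anion by the ketone should outrun loss of bromide or protonation.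

Step 7
Reactants: 15 [2-bromo-3,4-dimethoxy-6-(phenylsulfonylmethyl)phenyl](3-bromo-4,5-dimethoxyphenyl)methanone
Product: 16 3-bromo-2-(3-bromo-4,5-dimethoxybenzyl)-4,5-dimethoxybenzyl phenyl sulfone
Conditions: Et3SiH (4 equiv), CF3CO2H, CH2Cl2, 0 to 45 °C
Reagents that add atoms: none
Why: Ionic hydrogenation (carbonyl protonation, hydride transfer from silicon, ionisation of the benzhydrol to a cation stabilised by the para-methoxy group of each ring, second hydride transfer) should reduce the diaryl ketone to the methylene bridge without touching the aryl bromides or the sulfone.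

Step 8
Reactants: 16 3-bromo-2-(3-bromo-4,5-dimethoxybenzyl)-4,5-dimethoxybenzyl phenyl sulfone
Product: 19 3-bromo-2-(3-bromo-4,5-dimethoxybenzyl)-4,5-dimethoxybenzaldehyde, via lithiated sulfone 17 (not isolated), via α-silyloxy sulfone 18 (not isolated)
Conditions: LiN(SiMe3)2, THF, −78 °C; then Me3SiOOSiMe3, −78 °C to rt
Reagents that add atoms: bis(trimethylsilyl) peroxide, C[Si](C)(C)OO[Si](C)(C)C
Why: Oxidative desulfonylation: the sulfone α-carbanion (far more acidic than the diarylmethane CH2) is silyloxylated by the peroxide, and the α-silyloxy sulfone collapses with loss of benzenesulfinate to the aldehyde.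

Step 9
Reactants: 19 3-bromo-2-(3-bromo-4,5-dimethoxybenzyl)-4,5-dimethoxybenzaldehyde
Product: 20 3-bromo-2-(3-bromo-4,5-dihydroxybenzyl)-4,5-dihydroxybenzaldehyde
Conditions: BBr3 (excess), CH2Cl2, −78 to 0 °C; then ice-water
Reagents that add atoms: none
Why: BBr3 cleaves aryl methyl ethers by Lewis acid–base complexation and bromide attack on the methyl group, and an aryl aldehyde, unlike a benzylic alcohol, is not turned into a benzylic bromide, while the excess reagent keeps ring B deactivated toward the coordinated carbonyl.

Step 10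
Reactants: 20 3-bromo-2-(3-bromo-4,5-dihydroxybenzyl)-4,5-dihydroxybenzaldehyde
Product: 21 5-hydroxyisoavrainvilleol, 3-bromo-5-[2-bromo-3,4-dihydroxy-6-(hydroxymethyl)benzyl]benzene-1,2-diol
Conditions: NaBH4 (excess), THF–H2O, 0 °C; work-up at pH 6
Reagents that add atoms: none
Why: Borohydride reduction of the aryl aldehyde to the primary benzylic alcohol tolerates free phenols and aryl bromides, and the near-neutral, methanol-free work-up avoids ionisation of the para-hydroxybenzylic alcohol.

**Compound list**

1 | 2-bromo-3,4-dimethoxybenzaldehyde | O=Cc1ccc(OC)c(OC)c1Br | starting material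
2 | 2-bromo-3,4-dimethoxyphenyl formate | O=COc1ccc(OC)c(OC)c1Br | intermediate (not isolated)
3 | 2-bromo-3,4-dimethoxyphenol | Oc1ccc(OC)c(OC)c1Br | intermediate
4 | 2-bromo-6-iodo-3,4-dimethoxyphenol | Oc1c(I)cc(OC)c(OC)c1Br | intermediate
5 | (2-bromo-6-iodo-3,4-dimethoxyphenoxy)trimethylsilane | COc1cc(I)c(O[Si](C)(C)C)c(Br)c1OC | intermediate (not isolated)
6 | lithium 2-bromo-3,4-dimethoxy-6-(trimethylsilyl)phenoxide | [Li+].[O-]c1c(Br)c(OC)c(OC)cc1[Si](C)(C)C | intermediate (not isolated)
7 | 2-bromo-3,4-dimethoxy-6-(trimethylsilyl)phenyl trifluoromethanesulfonate | COc1cc([Si](C)(C)C)c(OS(=O)(=O)C(F)(F)F)c(Br)c1OC | intermediate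
8 | 3-bromo-4,5-dimethoxybenzaldehyde | O=Cc1cc(OC)c(OC)c(Br)c1 | starting material
9 | methyl phenyl sulfone | CS(=O)(=O)c1ccccc1 | starting material
10 | (phenylsulfonyl)methyllithium | [Li+].[CH2-]S(=O)(=O)c1ccccc1 | intermediate (not isolated)
11 | 1-(3-bromo-4,5-dimethoxyphenyl)-2-(phenylsulfonyl)ethan-1-ol, racemic | OC(CS(=O)(=O)c1ccccc1)c1cc(OC)c(OC)c(Br)c1 | intermediate
12 | 1-(3-bromo-4,5-dimethoxyphenyl)-2-(phenylsulfonyl)ethan-1-one | O=C(CS(=O)(=O)c1ccccc1)c1cc(OC)c(OC)c(Br)c1 | intermediate
13 | 3-bromo-4,5-dimethoxybenzyne (3-bromo-1,2-didehydro-4,5-dimethoxybenzene) | COC1=CC#CC(Br)=C1OC | intermediate (not isolated)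
14 | cesium 2-bromo-8-(3-bromo-4,5-dimethoxyphenyl)-3,4-dimethoxy-7-(phenylsulfonyl)bicyclo[4.2.0]octa-1,3,5-trien-8-olate, racemic, relative configuration of the two ring carbons not controlled (both stereocentres vanish on ring opening) | [Cs+].[O-]C1(c2cc(OC)c(OC)c(Br)c2)C(S(=O)(=O)c2ccccc2)c2cc(OC)c(OC)c(Br)c21 | intermediate (not isolated)
15 | [2-bromo-3,4-dimethoxy-6-(phenylsulfonylmethyl)phenyl](3-bromo-4,5-dimethoxyphenyl)methanone | O=C(c1cc(OC)c(OC)c(Br)c1)c1c(Br)c(OC)c(OC)cc1CS(=O)(=O)c1ccccc1 | intermediate
16 | 3-bromo-2-(3-bromo-4,5-dimethoxybenzyl)-4,5-dimethoxybenzyl phenyl sulfone | COc1cc(CS(=O)(=O)c2ccccc2)c(Cc2cc(OC)c(OC)c(Br)c2)c(Br)c1OC | intermediate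
17 | lithium salt of the α-sulfonyl carbanion of 16 | [Li+].COc1cc([CH-]S(=O)(=O)c2ccccc2)c(Cc2cc(OC)c(OC)c(Br)c2)c(Br)c1OC | intermediate (not isolated)
18 | [3-bromo-2-(3-bromo-4,5-dimethoxybenzyl)-4,5-dimethoxyphenyl](trimethylsilyloxy)methyl phenyl sulfone, racemic | COc1cc(C(O[Si](C)(C)C)S(=O)(=O)c2ccccc2)c(Cc2cc(OC)c(OC)c(Br)c2)c(Br)c1OC | intermediate (not isolated)
19 | 3-bromo-2-(3-bromo-4,5-dimethoxybenzyl)-4,5-dimethoxybenzaldehyde | COc1cc(C=O)c(Cc2cc(OC)c(OC)c(Br)c2)c(Br)c1OC | intermediate
20 | 3-bromo-2-(3-bromo-4,5-dihydroxybenzyl)-4,5-dihydroxybenzaldehyde | O=Cc1cc(O)c(O)c(Br)c1Cc1cc(O)c(O)c(Br)c1 | intermediate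
21 | 5-hydroxyisoavrainvilleol, 3-bromo-5-[2-bromo-3,4-dihydroxy-6-(hydroxymethyl)benzyl]benzene-1,2-diol (no stereocentres) | OCc1cc(O)c(O)c(Br)c1Cc1cc(O)c(O)c(Br)c1 | target

**Totals.** Total step count: 10. Longest linear sequence: 8 steps (steps 1, 2, 3, 6, 7, 8, 9, 10).

**Steps most likely to fail**

Step 6 (aryne insertion). The enolate may add at the wrong aryne terminus. The ortho-bromoaryl anion may lose bromide or be protonated before it closes onto the ketone, giving simple α-arylation or products of a second aryne. Fallback, setting out from 8 and returning at 16: NaBH4 in MeOH should reduce 8 to (3-bromo-4,5-dimethoxyphenyl)methanol F1. Aqueous HBr in CH2Cl2 should convert part of this alcohol to 1-bromo-5-(bromomethyl)-2,3-dimethoxybenzene F2. PhSO2Na in DMF should then displace the benzylic bromide to give 3-bromo-4,5-dimethoxybenzyl phenyl sulfone F3. Friedel–Crafts benzylation of the sulfone with the benzylic alcohol (Sc(OTf)3 catalyst, MeNO2, 60 °C, slow addition of the alcohol to an excess of the sulfone) should place the benzyl group para to the C5 methoxy group, between the bromine and the sulfonylmethyl group. That is compound 16, and the route continues with step 8. This forms only the bridge bond, with ring A as the nucleophile.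

Step 8 (sulfone to aldehyde). Oxygen transfer to the carbanion may be incomplete, and the aldehyde, once formed, may be attacked by carbanion that has not yet been oxidised. Fallback, setting out from 16 and returning at 19: the carbanion generated with LiN(SiMe3)2 would be trapped with MeSSMe to give [3-bromo-2-(3-bromo-4,5-dimethoxybenzyl)-4,5-dimethoxyphenyl](methylthio)methyl phenyl sulfone F4. This is a masked aldehyde that never coexists with the carbanion. Hydrolysis in aqueous HCl–MeOH at 50 °C should release 19 with loss of benzenesulfinic acid and methanethiol.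

Step 9 (demethylation of the aldehyde). The Lewis-acid-coordinated aldehyde may be attacked by ring B (Bradsher-type cyclodehydration toward an anthracene), or ether cleavage may stop short. Fallback, setting out from 19 and returning at 21: NaBH4 in THF–MeOH should give [3-bromo-2-(3-bromo-4,5-dimethoxybenzyl)-4,5-dimethoxyphenyl]methanol F5. BBr3 in CH2Cl2 should then cleave the four ethers and convert the benzylic hydroxyl to the bromide, giving 3-bromo-5-[2-bromo-6-(bromomethyl)-3,4-dihydroxybenzyl]benzene-1,2-diol F6. Solvolysis of this para-hydroxybenzylic bromide in dilute aqueous acetone at rt should deliver 21.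

**Further compounds**

F1 | step 6 | (3-bromo-4,5-dimethoxyphenyl)methanol | OCc1cc(OC)c(OC)c(Br)c1
F2 | step 6 | 1-bromo-5-(bromomethyl)-2,3-dimethoxybenzene | COc1cc(CBr)cc(Br)c1OC
F3 | step 6 | 3-bromo-4,5-dimethoxybenzyl phenyl sulfone | COc1cc(CS(=O)(=O)c2ccccc2)cc(Br)c1OC
F4 | step 8 | [3-bromo-2-(3-bromo-4,5-dimethoxybenzyl)-4,5-dimethoxyphenyl](methylthio)methyl phenyl sulfone, racemic | COc1cc(C(SC)S(=O)(=O)c2ccccc2)c(Cc2cc(OC)c(OC)c(Br)c2)c(Br)c1OC
F5 | step 9 | [3-bromo-2-(3-bromo-4,5-dimethoxybenzyl)-4,5-dimethoxyphenyl]methanol | COc1cc(CO)c(Cc2cc(OC)c(OC)c(Br)c2)c(Br)c1OC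
F6 | step 9 | 3-bromo-5-[2-bromo-6-(bromomethyl)-3,4-dihydroxybenzyl]benzene-1,2-diol | Oc1cc(CBr)c(Cc2cc(O)c(O)c(Br)c2)c(Br)c1O
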